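**Retrosynthetic overview**

1. The naphthalene bicycle is bought as menadione and carried as its 1,4-dimethyl ether; no ring is formed in the route, and the quinone ring is unmasked in the last step.
2. Key disconnection: the side-chain bond C11'–C12' (C1' = ring-bound CH2), between the methyl-bearing CH and the CH2 beyond it. A C31 primary Grignard reagent and a C27 secondary tosylate are joined by copper-catalysed SN2 coupling with inversion, which sets C11' in the same operation.
3. Enabling feature: C11' carries only CH3, C10'H2 and C12'H2, a 2-alkyl (methylcarbinyl) position, the least hindered class of secondary carbon and available as an (R)-carbinol from (R)-propylene oxide. C12' is homoallylic to the C14'=C15' alkene, so its Grignard reagent is a plain primary alkyl and not an allyl metal.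
4. Right half: (S)-citronellol → chloride (latent Grignard) → ozonolysis, iodide, acetylide → carboalumination and Ni coupling with the chloromethyl-dimethoxynaphthalene (2'E) → Grignard opening of (R)-propylene oxide → tosylate.
5. Left half: geranylgeraniol → one-carbon homologation (Wittig, hydroboration) → chloride → terminal allylic oxidation → allylic bromide, coupled with (R)-citronellylmagnesium bromide. All three stereocentres are bought.

Key step: step 17

Remark: (S)-citronellol, (R)-citronellyl bromide and (R)-propylene oxide are taken as enantiopure, because the three remote stereocentres cannot be enriched later in the route.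

**Route**

Step 1
Reactants: 1 menadione
Product: 3 1,4-dimethoxy-2-methylnaphthalene, via menadiol 2 (not isolated)
Conditions: Na2S2O4, n-Bu4NBr (cat.), THF/H2O, rt; then aq KOH, Me2SO4, rt (N2)
Reagents that add atoms: dimethyl sulfate COS(=O)(=O)OC
Why: Dithionite reduction of the quinone followed by in-situ double Williamson O-methylation (reductive methylation) should mask the quinone as an ether that is stable to organoaluminium and Grignard reagents.

Step 2
Reactants: 3 1,4-dimethoxy-2-methylnaphthalene
Product: 4 2-(chloromethyl)-1,4-dimethoxy-3-methylnaphthalene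
Conditions: (CH2O)n, 37% aq HCl, AcOH, rt
Reagents that add atoms: formaldehyde (as paraformaldehyde) C=O; hydrogen chloride Cl
Why: Blanc chloromethylation should occur at C3, the only free position of the electron-rich dimethoxy ring.

Step 3
Reactants: 5 (S)-citronellol
Product: 6 (S)-citronellyl chloride
Conditions: PPh3, CCl4, 70 °C
Reagents that add atoms: carbon tetrachloride ClC(Cl)(Cl)Cl
Why: Appel chlorination of the primary alcohol leaves the stereocentre untouched and installs a chloride that is inert in steps 4–7 and serves as a latent Grignard reagent in step 8.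

Step 4
Reactants: 6 (S)-citronellyl chloride
Product: 8 (4S)-6-chloro-4-methylhexan-1-ol, via aldehyde 7 (not isolated)
Conditions: O3, CH2Cl2/MeOH, −78 °C; then NaBH4, −78 °C → rt
Reagents that add atoms: ozone [O-][O+]=O
Why: Ozonolysis of the trisubstituted alkene with reductive work-up should give the primary alcohol, the alkyl chloride being inert to both reagents.

Step 5
Reactants: 8 (4S)-6-chloro-4-methylhexan-1-ol
Product: 9 (3S)-1-chloro-6-iodo-3-methylhexane
Conditions: I2, PPh3, imidazole, CH2Cl2, 0 °C → rt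
Reagents that add atoms: iodine II
Why: Appel-type iodination of the primary alcohol proceeds by SN2 displacement of the alkoxyphosphonium ion and does not touch the chloride.

Step 6
Reactants: 9 (3S)-1-chloro-6-iodo-3-methylhexane
Product: 10 (6S)-8-chloro-6-methyloct-1-yne
Conditions: HC≡CLi·H2NCH2CH2NH2, DMSO, 10–15 °C
Reagents that add atoms: lithium acetylide (ethylenediamine complex) [Li]C#C
Why: SN2 alkylation of lithium acetylide should be selective for the primary iodide over the primary chloride, as in the monoalkynylation of bromo-chloroalkanes.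

Step 7
Reactants: 10 (6S)-8-chloro-6-methyloct-1-yne; 4 2-(chloromethyl)-1,4-dimethoxy-3-methylnaphthalene
Product: 12 2-[(2E,7S)-9-chloro-3,7-dimethylnon-2-en-1-yl]-1,4-dimethoxy-3-methylnaphthalene, via alkenylalane 11 (not isolated)
Conditions: Me3Al, Cp2ZrCl2 (25 mol %), ClCH2CH2Cl, 0 °C → rt; volatiles removed; then 4, Ni(PPh3)4 (3 mol %, from NiCl2(PPh3)2/n-BuLi), THF, rt
Reagents that add atoms: trimethylaluminium C[Al](C)C
Why: Negishi carboalumination adds Me and Al syn across the alkyne (Me to the internal carbon) and the Ni(0)-catalysed cross-coupling of the alkenylalane with the benzylic chloride proceeds with retention, so the 2'E alkene is set, while the primary alkyl chloride is inert to both stages.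

Step 8
Reactants: 12 2-[(2E,7S)-9-chloro-3,7-dimethylnon-2-en-1-yl]-1,4-dimethoxy-3-methylnaphthalene; 13 (R)-propylene oxide
Product: 15 (2R,6S,10E)-12-(1,4-dimethoxy-3-methylnaphthalen-2-yl)-6,10-dimethyldodec-10-en-2-ol, via Grignard reagent 14 (not isolated)
Conditions: Mg (BrCH2CH2Br-activated), THF, 60 °C; then CuI (10 mol %), 13, −30 → 0 °C; aq NH4Cl
Reagents that add atoms: none
Why: Copper-catalysed epoxide ring opening by the primary Grignard reagent occurs at the unsubstituted CH2 of 13, so the C–O bond at its stereocentre is not broken and the carbinol should be (2R).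

Step 9
Reactants: 15 (2R,6S,10E)-12-(1,4-dimethoxy-3-methylnaphthalen-2-yl)-6,10-dimethyldodec-10-en-2-ol
Product: 16 (2R,6S,10E)-12-(1,4-dimethoxy-3-methylnaphthalen-2-yl)-6,10-dimethyldodec-10-en-2-yl 4-methylbenzenesulfonate
Conditions: TsCl, Et3N, Me3N·HCl (cat.), CH2Cl2, 0 °C
Reagents that add atoms: p-toluenesulfonyl chloride Cc1ccc(cc1)S(Cl)(=O)=O
Why: Amine-catalysed O-sulfonylation of the secondary alcohol forms the S–O bond only, so the carbinol configuration is retained.

Step 10
Reactants: 17 (2E,6E,10E)-geranylgeraniol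
Product: 18 (2E,6E,10E)-geranylgeranial
Conditions: MnO2 (activated), CH2Cl2, rt
Reagents that add atoms: none
Why: MnO2 oxidation is selective for the allylic alcohol and should give the enal without over-oxidation or loss of the 2E geometry.

Step 11
Reactants: 18 (2E,6E,10E)-geranylgeranial
Product: 19 (3E,7E,11E)-4,8,12,16-tetramethylheptadeca-1,3,7,11,15-pentaene
Conditions: Ph3PCH3Br, n-BuLi, THF, 0 °C; then 18, −78 °C → rt
Reagents that add atoms: methyltriphenylphosphonium bromide [Br-].C[P+](c1ccccc1)(c1ccccc1)c1ccccc1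
Why: Wittig methylenation of the enal should give the terminal 1,3-diene with the trisubstituted alkene geometry preserved.

Step 12
Reactants: 19 (3E,7E,11E)-4,8,12,16-tetramethylheptadeca-1,3,7,11,15-pentaene
Product: 21 (3E,7E,11E)-4,8,12,16-tetramethylheptadeca-3,7,11,15-tetraen-1-ol, via alkylborane 20 (not isolated)
Conditions: 9-BBN, THF, 0 °C → rt; then 3 M NaOH, 30% H2O2, 0 °C → rt
Reagents that add atoms: hydrogen peroxide OO
Why: Hydroboration–oxidation with 9-BBN places boron at the terminal carbon of the only monosubstituted alkene, far faster than at the trisubstituted alkenes, giving the homoallylic alcohol as in the homogeraniol preparation.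

Step 13
Reactants: 21 (3E,7E,11E)-4,8,12,16-tetramethylheptadeca-3,7,11,15-tetraen-1-ol
Product: 22 (6E,10E,14E)-17-chloro-2,6,10,14-tetramethylheptadeca-2,6,10,14-tetraene
Conditions: PPh3, CCl4, 70 °C
Reagents that add atoms: carbon tetrachloride ClC(Cl)(Cl)Cl
Why: Appel chlorination of the primary homoallylic alcohol installs the chloride that survives steps 14–16 and becomes the Grignard reagent of the key step.

Step 14
Reactants: 22 (6E,10E,14E)-17-chloro-2,6,10,14-tetramethylheptadeca-2,6,10,14-tetraene
Product: 23 (2E,6E,10E,14E)-17-chloro-2,6,10,14-tetramethylheptadeca-2,6,10,14-tetraen-1-ol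
Conditions: SeO2 (cat.), t-BuOOH, salicylic acid (cat.), CH2Cl2, 0 °C → rt; stopped at partial conversion, 22 recycled
Reagents that add atoms: selenium dioxide O=[Se]=O (catalytic oxygen carrier); tert-butyl hydroperoxide CC(C)(C)OO (terminal oxidant)
Why: Riley allylic oxidation (ene reaction, then [2,3]-sigmatropic shift) favours the E-methyl of the terminal isopropylidene group and should give the (E)-allylic alcohol.

Step 15
Reactants: 23 (2E,6E,10E,14E)-17-chloro-2,6,10,14-tetramethylheptadeca-2,6,10,14-tetraen-1-ol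
Product: 24 (2E,6E,10E,14E)-1-bromo-17-chloro-2,6,10,14-tetramethylheptadeca-2,6,10,14-tetraene
Conditions: CBr4, PPh3, CH2Cl2, −20 → 0 °C
Reagents that add atoms: carbon tetrabromide BrC(Br)(Br)Br
Why: Appel bromination at low temperature displaces the primary allylic alkoxyphosphonium ion by SN2 without allylic transposition.

Step 16
Reactants: 24 (2E,6E,10E,14E)-1-bromo-17-chloro-2,6,10,14-tetramethylheptadeca-2,6,10,14-tetraene; 25 (R)-citronellyl bromide
Product: 27 (6S,10E,14E,18E,22E)-25-chloro-2,6,10,14,18,22-hexamethylpentacosa-2,10,14,18,22-pentaene, via Grignard reagent 26 (not isolated)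
Conditions: 25, Mg, THF, 40 °C; then 24, Li2CuCl4 (5 mol %), THF, −78 → 0 °C
Reagents that add atoms: none
Why: Copper-catalysed Grignard cross-coupling with the primary allylic bromide (Li2CuCl4) should occur at the α-carbon with retention of the E geometry, the alkyl chloride being inert at or below 0 °C and the citronellyl stereocentre untouched.

Step 17
Reactants: 27 (6S,10E,14E,18E,22E)-25-chloro-2,6,10,14,18,22-hexamethylpentacosa-2,10,14,18,22-pentaene; 16 (2R,6S,10E)-12-(1,4-dimethoxy-3-methylnaphthalen-2-yl)-6,10-dimethyldodec-10-en-2-yl 4-methylbenzenesulfonate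
Product: 29 2-[(2E,7R,11S,14E,18E,22E,26E,31S)-3,7,11,15,19,23,27,31,35-nonamethylhexatriaconta-2,14,18,22,26,34-hexaen-1-yl]-1,4-dimethoxy-3-methylnaphthalene, via Grignard reagent 28 (not isolated)
Conditions: 27 (1.5 equiv), Mg (BrCH2CH2Br-activated), THF, 60 °C; then added slowly to 16, CuI (10 mol %), TMEDA (20 mol %), LiOMe (1 equiv), THF, 0 °C
Reagents that add atoms: none
Why: The Grignard reagent 28 is transmetalated to an alkylcuprate (CuI/TMEDA, LiOMe as promoter) that attacks the tosylate carbon of 16 from the face opposite to the C–O bond (SN2-type oxidative addition, then reductive elimination), so the C–C bond should form with inversion. The closest known reaction type is the copper-catalysed cross-coupling of non-activated secondary alkyl tosylates with alkyl Grignard reagents, the catalytic form of the classical cuprate–tosylate substitution, both stereoinvertive. No ring is closed. The new stereocentre C11' is controlled solely by the (R)-configured tosylate carbon bought with (R)-propylene oxide, which inversion turns into the required (S) centre, while the centres at C7' and C31', the trisubstituted alkenes and the aryl methyl ethers are spectators. The step needs substitution at carbon to outrun E2 elimination and attack at sulfur, which is secured by the electrophile being a methylcarbinyl tosylate flanked only by CH3 and an unbranched CH2 and by the nucleophile being an unhindered primary alkyl whose homoallylic (not allylic) position excludes 1,3-transposition. In this one operation the C31 and C27 halves are joined, the last C–C bond of the C58 skeleton is made and the third stereocentre is set, leaving only the unmasking of the quinone.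

Step 18
Reactants: 29 2-[(2E,7R,11S,14E,18E,22E,26E,31S)-3,7,11,15,19,23,27,31,35-nonamethylhexatriaconta-2,14,18,22,26,34-hexaen-1-yl]-1,4-dimethoxy-3-methylnaphthalene
Product: 30 2-methyl-3-[(2E,7R,11S,14E,18E,22E,26E,31S)-3,7,11,15,19,23,27,31,35-nonamethylhexatriaconta-2,14,18,22,26,34-hexaen-1-yl]naphthalene-1,4-dione (CNP0210279.1)
Conditions: (NH4)2Ce(NO3)6, MeCN/CH2Cl2/H2O, 0 °C
Reagents that add atoms: water O
Why: Cerium(IV) oxidative demethylation of the 1,4-dimethoxyarene (two one-electron oxidations, ipso attack of water, loss of methanol) should give the quinone, with the isolated trisubstituted alkenes tolerated at 0 °C as in menaquinone syntheses.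

**Compound list**

1 | menadione (2-methylnaphthalene-1,4-dione) | CC1=CC(=O)c2ccccc2C1=O | starting material
2 | menadiol (2-methylnaphthalene-1,4-diol) | Cc1cc(O)c2ccccc2c1O | intermediate
3 | 1,4-dimethoxy-2-methylnaphthalene | COc1cc(C)c(OC)c2ccccc12 | intermediate
4 | 2-(chloromethyl)-1,4-dimethoxy-3-methylnaphthalene | COc1c(C)c(CCl)c(OC)c2ccccc12 | intermediate
5 | (S)-citronellol, (3S)-3,7-dimethyloct-6-en-1-ol | CC(C)=CCC[C@H](C)CCO | starting material
6 | (S)-citronellyl chloride, (6S)-8-chloro-2,6-dimethyloct-2-ene | CC(C)=CCC[C@H](C)CCCl | intermediate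
7 | (4S)-6-chloro-4-methylhexanal | O=CCC[C@H](C)CCCl | intermediate
8 | (4S)-6-chloro-4-methylhexan-1-ol | OCCC[C@H](C)CCCl | intermediate
9 | (3S)-1-chloro-6-iodo-3-methylhexane | ICCC[C@H](C)CCCl | intermediate
10 | (6S)-8-chloro-6-methyloct-1-yne | C#CCCC[C@H](C)CCCl | intermediate
11 | [(1E,6S)-8-chloro-2,6-dimethyloct-1-en-1-yl]dimethylalane | ClCC[C@@H](C)CCC/C(C)=C/[Al](C)C | intermediate
12 | 2-[(2E,7S)-9-chloro-3,7-dimethylnon-2-en-1-yl]-1,4-dimethoxy-3-methylnaphthalene | ClCC[C@@H](C)CCC/C(C)=C/Cc1c(C)c(OC)c2ccccc2c1OC | intermediate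
13 | (R)-propylene oxide, (2R)-2-methyloxirane | C[C@@H]1CO1 | starting material
14 | chloro[(3S,7E)-9-(1,4-dimethoxy-3-methylnaphthalen-2-yl)-3,7-dimethylnon-7-en-1-yl]magnesium | Cl[Mg]CC[C@@H](C)CCC/C(C)=C/Cc1c(C)c(OC)c2ccccc2c1OC | intermediate
15 | (2R,6S,10E)-12-(1,4-dimethoxy-3-methylnaphthalen-2-yl)-6,10-dimethyldodec-10-en-2-ol | C[C@@H](O)CCC[C@@H](C)CCC/C(C)=C/Cc1c(C)c(OC)c2ccccc2c1OC | intermediate
16 | (2R,6S,10E)-12-(1,4-dimethoxy-3-methylnaphthalen-2-yl)-6,10-dimethyldodec-10-en-2-yl 4-methylbenzenesulfonate | Cc1ccc(cc1)S(=O)(=O)O[C@H](C)CCC[C@@H](C)CCC/C(C)=C/Cc1c(C)c(OC)c2ccccc2c1OC | intermediate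
17 | (2E,6E,10E)-geranylgeraniol, (2E,6E,10E)-3,7,11,15-tetramethylhexadeca-2,6,10,14-tetraen-1-ol | CC(C)=CCC/C(C)=C/CC/C(C)=C/CC/C(C)=C/CO | starting material
18 | (2E,6E,10E)-geranylgeranial | CC(C)=CCC/C(C)=C/CC/C(C)=C/CC/C(C)=C/C=O | intermediate
19 | (3E,7E,11E)-4,8,12,16-tetramethylheptadeca-1,3,7,11,15-pentaene | CC(C)=CCC/C(C)=C/CC/C(C)=C/CC/C(C)=C/C=C | intermediate
20 | 9-[(3E,7E,11E)-4,8,12,16-tetramethylheptadeca-3,7,11,15-tetraen-1-yl]-9-borabicyclo[3.3.1]nonane | CC(C)=CCC/C(C)=C/CC/C(C)=C/CC/C(C)=C/CCB1C2CCCC1CCC2 | intermediate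
21 | (3E,7E,11E)-4,8,12,16-tetramethylheptadeca-3,7,11,15-tetraen-1-ol | CC(C)=CCC/C(C)=C/CC/C(C)=C/CC/C(C)=C/CCO | intermediate
22 | (6E,10E,14E)-17-chloro-2,6,10,14-tetramethylheptadeca-2,6,10,14-tetraene | CC(C)=CCC/C(C)=C/CC/C(C)=C/CC/C(C)=C/CCCl | intermediate
23 | (2E,6E,10E,14E)-17-chloro-2,6,10,14-tetramethylheptadeca-2,6,10,14-tetraen-1-ol | OC/C(C)=C/CC/C(C)=C/CC/C(C)=C/CC/C(C)=C/CCCl | intermediate
24 | (2E,6E,10E,14E)-1-bromo-17-chloro-2,6,10,14-tetramethylheptadeca-2,6,10,14-tetraene | BrC/C(C)=C/CC/C(C)=C/CC/C(C)=C/CC/C(C)=C/CCCl | intermediate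
25 | (R)-citronellyl bromide, (6R)-8-bromo-2,6-dimethyloct-2-ene | CC(C)=CCC[C@@H](C)CCBr | starting material
26 | bromo[(3R)-3,7-dimethyloct-6-en-1-yl]magnesium | CC(C)=CCC[C@@H](C)CC[Mg]Br | intermediate
27 | (6S,10E,14E,18E,22E)-25-chloro-2,6,10,14,18,22-hexamethylpentacosa-2,10,14,18,22-pentaene | CC(C)=CCC[C@@H](C)CCC/C(C)=C/CC/C(C)=C/CC/C(C)=C/CC/C(C)=C/CCCl | intermediate
28 | chloro[(3E,7E,11E,15E,20S)-4,8,12,16,20,24-hexamethylpentacosa-3,7,11,15,23-pentaen-1-yl]magnesium | CC(C)=CCC[C@@H](C)CCC/C(C)=C/CC/C(C)=C/CC/C(C)=C/CC/C(C)=C/CC[Mg]Cl | intermediate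
29 | 2-[(2E,7R,11S,14E,18E,22E,26E,31S)-3,7,11,15,19,23,27,31,35-nonamethylhexatriaconta-2,14,18,22,26,34-hexaen-1-yl]-1,4-dimethoxy-3-methylnaphthalene | CC(C)=CCC[C@@H](C)CCC/C(C)=C/CC/C(C)=C/CC/C(C)=C/CC/C(C)=C/CC[C@@H](C)CCC[C@@H](C)CCC/C(C)=C/Cc1c(C)c(OC)c2ccccc2c1OC | intermediate
30 | 2-methyl-3-[(2E,7R,11S,14E,18E,22E,26E,31S)-3,7,11,15,19,23,27,31,35-nonamethylhexatriaconta-2,14,18,22,26,34-hexaen-1-yl]naphthalene-1,4-dione | CC(C)=CCC[C@@H](C)CCC/C(C)=C/CC/C(C)=C/CC/C(C)=C/CC/C(C)=C/CC[C@@H](C)CCC[C@@H](C)CCC/C(C)=C/CC1=C(C)C(=O)c2ccccc2C1=O | target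

**Step count and risks**

Total step count: 18. Longest linear sequence: 9 steps (steps 3–9, 17, 18; the branch through steps 10–16, 17, 18 is equally long).

Steps most likely to fail:

1. Step 17. Base-induced E2 elimination of the secondary tosylate or attack of the Grignard reagent at sulfur may outrun substitution at carbon, and formation of the C31 Grignard reagent may be eroded by Wurtz dimerisation. The fallback moves the stereoinvertive C–C bond formation to an α-triflyloxy ester, a far better SN2 electrophile, and joins the halves one bond further on (C9'–C10') by a primary–primary coupling. It sets out from Grignard reagent 28 and Grignard reagent 14 (made from 12, so that steps 8 and 9 fall away) and comes back to the route at 29. Ethyl (R)-lactate is treated with Tf2O and 2,6-lutidine (CH2Cl2, −78 °C) to give ethyl (2R)-2-{[(trifluoromethyl)sulfonyl]oxy}propanoate F1. Coupling of 28 with F1 under ZnCl2 catalysis (THF, 0 °C) should give, with inversion, ethyl (2R,5E,9E,13E,17E,22S)-2,6,10,14,18,22,26-heptamethylheptacosa-5,9,13,17,25-pentaenoate F2. LiAlH4 (Et2O, 0 °C) reduces it to (2R,5E,9E,13E,17E,22S)-2,6,10,14,18,22,26-heptamethylheptacosa-5,9,13,17,25-pentaen-1-ol F3, and TsCl/Et3N converts this into the primary 4-methylbenzenesulfonate F4. Li2CuCl4-catalysed coupling of F4 with 14 (THF, −20 → 0 °C) should give 29.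

2. Step 14. The ene reaction may discriminate poorly between the terminal isopropylidene group and the three internal trisubstituted alkenes, and the allylic alcohol may be over-oxidised to the enal. The fallback replaces direct C–H oxidation by cleavage and rebuilding of the terminal alkene; it sets out from 22 and comes back at 23. Terminal-selective bromohydrin formation (NBS, THF/H2O, 0 °C) gives the racemic bromohydrin 3-bromo-17-chloro-2,6,10,14-tetramethylheptadeca-6,10,14-trien-2-ol F5. K2CO3 in MeOH closes the terminal epoxide F6, and periodic acid (THF/Et2O, 0 °C) cleaves it to (4E,8E,12E)-15-chloro-4,8,12-trimethylpentadeca-4,8,12-trienal F7. Wittig reaction with ethyl 2-(triphenylphosphoranylidene)propanoate (CH2Cl2, rt) should give ethyl (2E,6E,10E,14E)-17-chloro-2,6,10,14-tetramethylheptadeca-2,6,10,14-tetraenoate F8, and DIBAL-H (CH2Cl2, −78 °C) reduces it to 23.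

3. Step 16. Attack at the γ-carbon with allylic transposition may give a branched isomer, the E geometry may erode through an allylcopper intermediate, and Wurtz-type homocoupling may consume the bromide. The fallback is a Julia-type sulfone alkylation followed by desulfonylation; it sets out from 25 and 24 and comes back at 27. Displacement of 25 with PhSO2Na (DMF, 60 °C) gives {[(3R)-3,7-dimethyloct-6-en-1-yl]sulfonyl}benzene F9. Its α-lithio derivative (n-BuLi, THF, −78 °C) is alkylated by 24 at the primary allylic carbon only, giving the alkylated sulfone F10 as a mixture of epimers at the sulfonyl-bearing carbon. Reductive desulfonylation (6% Na(Hg), Na2HPO4, MeOH/THF, −20 °C) should give 27.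

Further compounds
F1 | step 17 | ethyl (2R)-2-{[(trifluoromethyl)sulfonyl]oxy}propanoate | CCOC(=O)[C@@H](C)OS(=O)(=O)C(F)(F)F
F2 | step 17 | ethyl (2R,5E,9E,13E,17E,22S)-2,6,10,14,18,22,26-heptamethylheptacosa-5,9,13,17,25-pentaenoate | CC(C)=CCC[C@@H](C)CCC/C(C)=C/CC/C(C)=C/CC/C(C)=C/CC/C(C)=C/CC[C@@H](C)C(=O)OCC
F3 | step 17 | (2R,5E,9E,13E,17E,22S)-2,6,10,14,18,22,26-heptamethylheptacosa-5,9,13,17,25-pentaen-1-ol | CC(C)=CCC[C@@H](C)CCC/C(C)=C/CC/C(C)=C/CC/C(C)=C/CC/C(C)=C/CC[C@@H](C)CO
F4 | step 17 | (2R,5E,9E,13E,17E,22S)-2,6,10,14,18,22,26-heptamethylheptacosa-5,9,13,17,25-pentaen-1-yl 4-methylbenzenesulfonate | CC(C)=CCC[C@@H](C)CCC/C(C)=C/CC/C(C)=C/CC/C(C)=C/CC/C(C)=C/CC[C@@H](C)COS(=O)(=O)c1ccc(C)cc1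
F5 | step 14 | (6E,10E,14E)-3-bromo-17-chloro-2,6,10,14-tetramethylheptadeca-6,10,14-trien-2-ol (racemic) | CC(C)(O)C(Br)CC/C(C)=C/CC/C(C)=C/CC/C(C)=C/CCCl
F6 | step 14 | 3-[(3E,7E,11E)-14-chloro-3,7,11-trimethyltetradeca-3,7,11-trien-1-yl]-2,2-dimethyloxirane (racemic) | CC1(C)OC1CC/C(C)=C/CC/C(C)=C/CC/C(C)=C/CCCl
F7 | step 14 | (4E,8E,12E)-15-chloro-4,8,12-trimethylpentadeca-4,8,12-trienal | O=CCC/C(C)=C/CC/C(C)=C/CC/C(C)=C/CCCl
F8 | step 14 | ethyl (2E,6E,10E,14E)-17-chloro-2,6,10,14-tetramethylheptadeca-2,6,10,14-tetraenoate | CCOC(=O)/C(C)=C/CC/C(C)=C/CC/C(C)=C/CC/C(C)=C/CCCl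
F9 | step 16 | {[(3R)-3,7-dimethyloct-6-en-1-yl]sulfonyl}benzene | CC(C)=CCC[C@@H](C)CCS(=O)(=O)c1ccccc1
F10 | step 16 | {[(6R,10E,14E,18E,22E)-25-chloro-2,6,10,14,18,22-hexamethylpentacosa-2,10,14,18,22-pentaen-8-yl]sulfonyl}benzene (epimers at C8) | CC(C)=CCC[C@@H](C)CC(S(=O)(=O)c1ccccc1)C/C(C)=C/CC/C(C)=C/CC/C(C)=C/CC/C(C)=C/CCCl
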